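**Retrosynthetic overview**
1. Feature: the target is a 6,8''-biflavone. Its axis runs from C6 of ring A of the acacetin half (u1) to C8 of ring A of the 7-O-methylapigenin half (u2). All four ortho positions carry oxygen (u1-O5, u1-O7, u2-O7, pyranone u2-O1), and one CH2 group can span u1-O5 and u2-O7.
2. Endgame disconnections: three O-benzyl groups (hydrogenolysis), the u2-O7 methyl (alkylation of the one phenol not hydrogen-bonded to a C4 carbonyl), and the O-CH2-O bridge (acid methanolysis).
3. Key disconnection: u1-C6 to u2-C8. It leads back to the mixed formaldehyde acetal of u1-O5 and u2-O7 with iodine on u2-C8, and intramolecular palladium-catalysed C-H arylation closes a seven-membered dibenzo[d,f][1,3]dioxepine.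
4. The acetal comes from 7-O-benzylacacetin (O5 as nucleophile) and the chloromethyl ether of an 8-iodo-7-hydroxyflavone. That flavone is built from 2,4,6-trihydroxyacetophenone and 4-(benzyloxy)benzaldehyde by the chalcone route.
5. Ring order: u1 is bought complete. Pyranone ring C of u2 closes first (step 5), the temporary dioxepine second (step 11), and the dioxepine is opened again in step 12.

Key step: step 11

Assumption: the target string fixes no configuration at the C6-C8'' axis and contains no stereocentre, so the biaryl is made as the racemic mixture of atropisomers.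

**Route**

Step 1
Reactants: 1 acacetin
Product: 2 7-O-benzylacacetin, 7-(benzyloxy)-5-hydroxy-2-(4-methoxyphenyl)-4H-chromen-4-one
Conditions: BnBr (1.1 equiv), K2CO3, DMF, rt
Reagents that add atoms: benzyl bromide, BrCc1ccccc1
Why: Williamson etherification, in which the free, acidic 7-OH reacts while the 5-OH is held in a hydrogen bond to the C4 carbonyl and stays untouched under carbonate at room temperature.

Step 2
Reactants: 3 2,4,6-trihydroxyacetophenone (dried)
Product: 4 1-[2,6-dihydroxy-4-(methoxymethoxy)phenyl]ethan-1-one
Conditions: MOMCl (1.0 equiv), K2CO3, acetone, 0 °C to rt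
Reagents that add atoms: chloromethyl methyl ether, COCCl
Why: Williamson-type O-alkylation, in which the 4-OH para to the acetyl group is the most acidic hydroxyl and the only one never hydrogen-bonded to the ketone, so it should react first with one equivalent of MOMCl, and any bis-ether is removed by chromatography.

Step 3
Reactants: 4 1-[2,6-dihydroxy-4-(methoxymethoxy)phenyl]ethan-1-one
Product: 5 1-[2-(benzyloxy)-6-hydroxy-4-(methoxymethoxy)phenyl]ethan-1-one
Conditions: BnBr (1.05 equiv), K2CO3, DMF, rt
Reagents that add atoms: benzyl bromide, BrCc1ccccc1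
Why: Williamson etherification of one of two equivalent ortho hydroxyls, after which the remaining one is locked in a strong hydrogen bond to the ketone and resists a second alkylation under carbonate.

Step 4
Reactants: 5 1-[2-(benzyloxy)-6-hydroxy-4-(methoxymethoxy)phenyl]ethan-1-one; 6 4-(benzyloxy)benzaldehyde
Product: 7 (E)-1-[2-(benzyloxy)-6-hydroxy-4-(methoxymethoxy)phenyl]-3-[4-(benzyloxy)phenyl]prop-2-en-1-one
Conditions: KOH (aq), EtOH, rt
Reagents that add atoms: none
Why: Claisen-Schmidt condensation of a methyl ketone with a non-enolisable aldehyde, where E1cB dehydration gives the conjugated E-chalcone and the MOM and benzyl ethers are stable to base.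

Step 5
Reactants: 7 the E-chalcone
Product: 8 5-(benzyloxy)-2-[4-(benzyloxy)phenyl]-7-(methoxymethoxy)-4H-chromen-4-one
Conditions: I2 (10 mol %), DMSO, 125 °C
Reagents that add atoms: none
Why: Iodine-catalysed oxidative cyclisation of a 2'-hydroxychalcone with DMSO as terminal oxidant is the standard flavone synthesis, only the single free ortho phenol can close ring C so that the benzyl ends on O5 and the MOM group on O7, and any MOM loss caused by traces of HI merely anticipates step 6.

Step 6
Reactants: 8 the 7-O-MOM flavone
Product: 9 5-(benzyloxy)-2-[4-(benzyloxy)phenyl]-7-hydroxy-4H-chromen-4-one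
Conditions: 1 M HCl, MeOH-THF (1:1), 45 °C
Reagents that add atoms: none
Why: Acid-catalysed transacetalisation of an aryl MOM ether with methanol runs under conditions mild enough to leave the aryl benzyl ethers in place, the peri 5-O-benzyl included.

Step 7
Reactants: 9 the 7-hydroxyflavone
Product: 10 5-(benzyloxy)-2-[4-(benzyloxy)phenyl]-7-hydroxy-8-iodo-4H-chromen-4-one
Conditions: NIS (1.0 equiv), DMF, 0 °C to rt, dark
Reagents that add atoms: N-iodosuccinimide, O=C1CCC(=O)N1I
Why: Electrophilic aromatic iodination, in which 5,7-dioxygenated flavones with O5 alkylated are attacked at C8 (ortho to the free 7-OH and to O1, para to O5) rather than at C6, which the 5-O-benzyl group screens, one equivalent of NIS under neutral conditions limits diiodination, and the halogen is set before sulfur enters because iodonium reagents would attack a sulfide.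

Step 8
Reactants: 10 the 8-iodo-7-hydroxyflavone; 11 chloromethyl methyl sulfide
Product: 12 5-(benzyloxy)-2-[4-(benzyloxy)phenyl]-8-iodo-7-[(methylsulfanyl)methoxy]-4H-chromen-4-one
Conditions: NaH, NaI (cat.), DMF, 0 °C to rt
Reagents that add atoms: none
Why: Iodide-assisted Williamson alkylation of a phenoxide with ClCH2SMe is the usual entry to aryl methylthiomethyl ethers, and 10 offers only one free hydroxyl.

Step 9
Reactants: 12 the methylthiomethyl ether
Product: 13 5-(benzyloxy)-2-[4-(benzyloxy)phenyl]-7-(chloromethoxy)-8-iodo-4H-chromen-4-one (moisture-sensitive, used at once)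
Conditions: SO2Cl2 (1.0 equiv), CH2Cl2, 0 °C, 30 min; volatiles removed in vacuo
Reagents that add atoms: sulfuryl chloride, O=S(=O)(Cl)Cl
Why: Chlorinolysis of an O,S-acetal, in which sulfur is chlorinated far faster than the carbonyl-deactivated arenes and the chlorosulfonium ion fragments to the aryl chloromethyl ether, a known way to activate one phenol for an unsymmetrical formaldehyde acetal.

Step 10
Reactants: 13 the aryl chloromethyl ether; 2 7-O-benzylacacetin
Product: 14 mixed formaldehyde acetal joining u1-O5 to u2-O7, with iodine on u2-C8 and benzyl on u1-O7, u2-O5 and u2-O4'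
Conditions: 2, NaH, DMF, 0 °C; then 13 in THF, 0 °C to rt
Reagents that add atoms: none
Why: Williamson-type acetal formation, where full deprotonation with NaH breaks the chelate of the 5-OH and the resulting phenoxide should displace chloride from the alpha-chloro ether as it does with MOMCl, with no other acidic hydroxyl present in either partner.

Step 11
Reactants: 14 the iodinated mixed acetal
Product: 15 methylene-bridged 6,8''-biflavone (dibenzo[d,f][1,3]dioxepine spanning u1-O5 and u2-O7; the three benzyl ethers retained)
Conditions: Pd(OAc)2 (10 mol %), PCy3·HBF4 (20 mol %), PivOH (30 mol %), K2CO3 (2 equiv), Ag2CO3 (0.6 equiv), DMA (0.01 M), 110 °C, Ar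
Reagents that add atoms: none
Why: Phosphine-ligated zerovalent palladium generated from Pd(OAc)2 adds into the carbon-iodine bond at u2-C8, silver carbonate removes the iodide (free iodide is known to stall this catalysis with aryl iodides), and pivalate takes its place on divalent palladium. The pivalate then removes u1-C6-H by concerted metalation-deprotonation, helped by the two flanking oxygens that acidify this hydrogen and by the peri carbonyl, which turns the O5-CH2 bond towards C6. The resulting eight-membered diarylpalladacycle (Pd, u2-C8, u2-C7, O, CH2, O, u1-C5, u1-C6) collapses by reductive elimination, which closes the seven-membered dioxepine ring and makes the u1-C6 to u2-C8 bond. The closest known reaction type is pivalate-assisted intramolecular direct arylation of aryl halides across oxygen tethers, including seven-membered closures of bis(aryloxy)silanes to 2,2'-biphenol derivatives. No stereocentre is formed and the bridged axis arises as a racemate. Site selectivity on both rings is built in, because the iodide marks u2-C8 and the only ortho C-H next to O5 is C6 (the other ortho carbon is the fusion carbon C4a and C8 lies out of reach), while high dilution holds back intermolecular arylation.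

Step 12
Reactants: 15 the methylene-bridged biflavone
Product: 16 6,8''-biflavone with free u1-5-OH and u2-7-OH (u1-O7, u2-O5 and u2-O4' benzylated, u1-O4' methylated)
Conditions: HCl (4 M in dioxane)-MeOH (1:1), 60 °C
Reagents that add atoms: none
Why: Acid-catalysed transacetalisation, in which protonation of the u1 pyranone carbonyl makes the peri O5 a good leaving group, the O5-CH2 bond ionises to an oxocarbenium ion on u2-O7 that methanol carries off as its dimethyl acetal so that no free formaldehyde meets the electron-rich rings, the unactivated benzyl ethers on u1-O7 and u2-O4' are stable, and partial loss of the peri benzyl on u2-O5 would be harmless because it only bares a second chelated phenol that is inert in step 13 and due for release in step 14.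

Step 13
Reactants: 16 the biflavone diol
Product: 17 its u2-7-O-methyl ether
Conditions: MeI (1.2 equiv), K2CO3, DMF, rt
Reagents that add atoms: iodomethane, CI
Why: Williamson methylation under weak base discriminates by acidity and hydrogen bonding, since u2-7-OH is the only phenol not chelated to a C4 carbonyl and u1-5-OH stays unreactive towards a slight excess of MeI at room temperature.

Step 14
Reactants: 17 the tri-O-benzyl precursor
Product: 18 target CNP0290866.0
Conditions: H2 (1 atm), 10% Pd/C, THF-MeOH, rt
Reagents that add atoms: none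
Why: Catalytic hydrogenolysis of aryl benzyl ethers is routine on flavones, whose conjugated C2-C3 double bond, methyl ethers and biaryl bond are untouched at one atmosphere and room temperature.

**Compound list**
1 | acacetin, 5,7-dihydroxy-2-(4-methoxyphenyl)-4H-chromen-4-one | COc1ccc(cc1)-c1cc(=O)c2c(O)cc(O)cc2o1 | starting material
2 | 7-(benzyloxy)-5-hydroxy-2-(4-methoxyphenyl)-4H-chromen-4-one | COc1ccc(cc1)-c1cc(=O)c2c(O)cc(OCc3ccccc3)cc2o1 | intermediate
3 | 2,4,6-trihydroxyacetophenone | CC(=O)c1c(O)cc(O)cc1O | starting material
4 | 1-[2,6-dihydroxy-4-(methoxymethoxy)phenyl]ethan-1-one | CC(=O)c1c(O)cc(OCOC)cc1O | intermediate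
5 | 1-[2-(benzyloxy)-6-hydroxy-4-(methoxymethoxy)phenyl]ethan-1-one | CC(=O)c1c(O)cc(OCOC)cc1OCc1ccccc1 | intermediate
6 | 4-(benzyloxy)benzaldehyde | O=Cc1ccc(OCc2ccccc2)cc1 | starting material
7 | (E)-1-[2-(benzyloxy)-6-hydroxy-4-(methoxymethoxy)phenyl]-3-[4-(benzyloxy)phenyl]prop-2-en-1-one | O=C(/C=C/c1ccc(OCc2ccccc2)cc1)c1c(O)cc(OCOC)cc1OCc1ccccc1 | intermediate
8 | 5-(benzyloxy)-2-[4-(benzyloxy)phenyl]-7-(methoxymethoxy)-4H-chromen-4-one | COCOc1cc(OCc2ccccc2)c2c(=O)cc(-c3ccc(OCc4ccccc4)cc3)oc2c1 | intermediate
9 | 5-(benzyloxy)-2-[4-(benzyloxy)phenyl]-7-hydroxy-4H-chromen-4-one | Oc1cc(OCc2ccccc2)c2c(=O)cc(-c3ccc(OCc4ccccc4)cc3)oc2c1 | intermediate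
10 | 5-(benzyloxy)-2-[4-(benzyloxy)phenyl]-7-hydroxy-8-iodo-4H-chromen-4-one | Oc1cc(OCc2ccccc2)c2c(=O)cc(-c3ccc(OCc4ccccc4)cc3)oc2c1I | intermediate
11 | chloromethyl methyl sulfide | CSCCl | starting material
12 | 5-(benzyloxy)-2-[4-(benzyloxy)phenyl]-8-iodo-7-[(methylsulfanyl)methoxy]-4H-chromen-4-one | CSCOc1cc(OCc2ccccc2)c2c(=O)cc(-c3ccc(OCc4ccccc4)cc3)oc2c1I | intermediate
13 | 5-(benzyloxy)-2-[4-(benzyloxy)phenyl]-7-(chloromethoxy)-8-iodo-4H-chromen-4-one | ClCOc1cc(OCc2ccccc2)c2c(=O)cc(-c3ccc(OCc4ccccc4)cc3)oc2c1I | intermediate
14 | mixed formaldehyde acetal of u1-O5 and u2-O7, 8''-iodide, tri-O-benzyl | COc1ccc(cc1)-c1cc(=O)c2c(OCOc3cc(OCc4ccccc4)c4c(=O)cc(-c5ccc(OCc6ccccc6)cc5)oc4c3I)cc(OCc3ccccc3)cc2o1 | intermediate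
15 | methylene-bridged 6,8''-biflavone (dibenzo[d,f][1,3]dioxepine), tri-O-benzyl, racemic axis | COc1ccc(cc1)-c1cc(=O)c2c3OCOc4cc(OCc5ccccc5)c5c(=O)cc(-c6ccc(OCc7ccccc7)cc6)oc5c4-c3c(OCc3ccccc3)cc2o1 | intermediate
16 | 6,8''-biflavone with free u1-5-OH and u2-7-OH, tri-O-benzyl | COc1ccc(cc1)-c1cc(=O)c2c(O)c(-c3c(O)cc(OCc4ccccc4)c4c(=O)cc(-c5ccc(OCc6ccccc6)cc5)oc34)c(OCc3ccccc3)cc2o1 | intermediate
17 | u2-7-O-methyl ether of 16 | COc1ccc(cc1)-c1cc(=O)c2c(O)c(-c3c(OC)cc(OCc4ccccc4)c4c(=O)cc(-c5ccc(OCc6ccccc6)cc5)oc34)c(OCc3ccccc3)cc2o1 | intermediate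
18 | CNP0290866.0, 6-(acacetin)-8''-(7-O-methylapigenin) biflavone | COc1ccc(-c2cc(=O)c3c(O)c(-c4c(OC)cc(O)c5c(=O)cc(-c6ccc(O)cc6)oc45)c(O)cc3o2)cc1 | target

**Step count and risks**
Total steps: 14. Longest linear sequence: 13 (steps 2 to 14, starting from 3).

Step 11 (most likely to fail). The arylpalladium may lose its metal by protonation (hydrodeiodination), possibly after migration to the acetal CH2. That loss could outrun cleavage of the crowded C6-H. Iodide could also inhibit the catalyst, and intermolecular arylation could compete.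
- The fallback keeps the tether but marks both carbons. It sets out from 2 and 13 and rejoins the route at 15.
- Flavones with a free 5-OH and an alkylated O7 are iodinated at C6. Treating 2 with BnMe3N·ICl2 and CaCO3 in CH2Cl2-MeOH should therefore give 7-(benzyloxy)-5-hydroxy-6-iodo-2-(4-methoxyphenyl)-4H-chromen-4-one F1.
- The sodium salt of F1 is alkylated with 13 as in step 10 to give the 6,8''-diiodo mixed acetal F2.
- Intramolecular Ullmann coupling (activated copper powder, DMF, 120 °C) then joins the two iodinated carbons and gives 15. Ullmann coupling of 6- and 8-iodoflavone ethers is classical chemistry, and the tether removes its statistical problem.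

Step 12. The diaryl acetal may open incompletely. Forcing acid could then strip the non-peri benzyl ethers, which would erase the difference between the phenols, or start a Wessely-Moser ring opening and reclosure of u1.
- The fallback replaces protic solvolysis by chelation-directed halide cleavage of both peri groups and accepts a different protecting-group pattern. It sets out from 15 and rejoins the route at 18.
- MgBr2·OEt2 in toluene-Et2O at reflux binds each pyranone carbonyl together with its peri oxygen. Bromide then attacks the acetal CH2 on u1-O5 and the benzyl CH2 on u2-O5.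
- The aryl bromomethyl ether left on u2-O7 hydrolyses during cold aqueous work-up. This gives the di-O-benzyl biflavone with free u1-5-OH, u2-5-OH and u2-7-OH F3.
- MeI and K2CO3 methylate the only unchelated phenol of F3 to give the u2-7-O-methyl di-O-benzyl biflavone F4. Hydrogenolysis (H2, 10% Pd/C) of F4 gives 18.

Step 10. Adventitious water may hydrolyse the chloromethyl ether, with scrambling to the symmetrical acetal, while O-alkylation of the peri-hindered 5-phenoxide is slow.
- The fallback swaps the roles of the two halves. It sets out from 2, 11 and 10 and rejoins the route at 14.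
- Compound 2 is alkylated with 11 (NaH, NaI, DMF) to give 7-(benzyloxy)-2-(4-methoxyphenyl)-5-[(methylsulfanyl)methoxy]-4H-chromen-4-one F5.
- SO2Cl2 in CH2Cl2 at 0 °C converts F5 into 7-(benzyloxy)-5-(chloromethoxy)-2-(4-methoxyphenyl)-4H-chromen-4-one F6.
- The more acidic, unchelated phenol 10 is then alkylated with F6 under K2CO3 in DMF to give 14.

Further compounds
F1 | step 11 | 7-(benzyloxy)-5-hydroxy-6-iodo-2-(4-methoxyphenyl)-4H-chromen-4-one | COc1ccc(cc1)-c1cc(=O)c2c(O)c(I)c(OCc3ccccc3)cc2o1
F2 | step 11 | 6,8''-diiodo mixed formaldehyde acetal of u1-O5 and u2-O7, tri-O-benzyl | COc1ccc(cc1)-c1cc(=O)c2c(OCOc3cc(OCc4ccccc4)c4c(=O)cc(-c5ccc(OCc6ccccc6)cc5)oc4c3I)c(I)c(OCc3ccccc3)cc2o1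
F3 | step 12 | di-O-benzyl 6,8''-biflavone with free u1-5-OH, u2-5-OH and u2-7-OH | COc1ccc(cc1)-c1cc(=O)c2c(O)c(-c3c(O)cc(O)c4c(=O)cc(-c5ccc(OCc6ccccc6)cc5)oc34)c(OCc3ccccc3)cc2o1
F4 | step 12 | u2-7-O-methyl ether of F3 | COc1ccc(cc1)-c1cc(=O)c2c(O)c(-c3c(OC)cc(O)c4c(=O)cc(-c5ccc(OCc6ccccc6)cc5)oc34)c(OCc3ccccc3)cc2o1
F5 | step 10 | 7-(benzyloxy)-2-(4-methoxyphenyl)-5-[(methylsulfanyl)methoxy]-4H-chromen-4-one | COc1ccc(cc1)-c1cc(=O)c2c(OCSC)cc(OCc3ccccc3)cc2o1
F6 | step 10 | 7-(benzyloxy)-5-(chloromethoxy)-2-(4-methoxyphenyl)-4H-chromen-4-one | COc1ccc(cc1)-c1cc(=O)c2c(OCCl)cc(OCc3ccccc3)cc2o1
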